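**Plan**
- Numbering (germacrane): ring C1–C10 with C1=C2 (E), C3 ketone, C4=C5 (Z, C15 hydroxymethyl on C4), C6 (lactone O), C7, C8 (ester), C9, C10 (OH, C14 methyl); lactone C12(=O)–C11(=C13H2) fused at C6–C7.
- Retrosynthetic cuts, in order: C3–C4 of the ten-membered ring (ketone → carbinol → C3 aldehyde + C4 iodide), C1=C2 (Wittig), C8–O (ester, with inversion), C7–C8 (allylation), C7=C11 and O–C12 (metathesis, ester), C5–C6 (alkynylation).
- Enabling feature: C3 is the carbonyl between the C1=C2 and C4=C5 alkenes, so at the carbinol level it is the adduct of a C4 alkenyl metal and a C3 enal. Both carbons are electrophiles in the precursor (CHO and C–I) and are joined by reductive polarity reversal at C4 (CrCl2/NiCl2). The Z-C4=C5 alkene holds C4 cis to C6 of the trans-fused lactone ring.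
- Forward order: butenolide ring (metathesis) → α-methylene lactone ring with the C7–C8 bond (Barbier) → C8 ester → C1–C3 enal → ten-membered ring → dienone → deprotection.
- Stereochemistry: C6 from catalytic asymmetric alkynylation; C7 by addition anti to the C6 side chain; C8 by a closed chair transition state, then Mitsunobu inversion; C10 from (R)-citramalic acid; ester centre from (R)-2-methylbutanoic acid; Z-C4=C5 from trans-hydroalumination/iodination; E-C1=C2 from a stabilised Wittig reagent.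

Key step: step 13

Assumptions: compounds 1, 9, 14 and 18 are taken as purchasable. The (R,R)-antipode of ProPhenol is assumed to deliver the alkynyl group to the Re face of 2; if the opposite sense is found, the (S,S)-ligand is used instead.

**Route**

Step 1
Reactants: 1 tert-butyl(diphenyl)(prop-2-yn-1-yloxy)silane; 2 (E)-but-2-enal
Product: 3 (2E,4S)-7-[(tert-butyldiphenylsilyl)oxy]hept-2-en-5-yn-4-ol
Conditions: (R,R)-ProPhenol (10 mol%), Me2Zn (3 equiv), Ph3P=O (20 mol%), toluene, 4 °C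
Reagents that add atoms: none
Why: Zinc–ProPhenol catalysed asymmetric alkynylation of an enal (1,2-addition of the alkynylzinc), in which the chiral dinuclear zinc catalyst selects the aldehyde face and should set C6 as S.

Step 2
Reactants: 3 (2E,4S)-7-[(tert-butyldiphenylsilyl)oxy]hept-2-en-5-yn-4-ol
Product: 5 (2Z,4S,5E)-1-[(tert-butyldiphenylsilyl)oxy]-2-iodohepta-2,5-dien-4-ol, via sodium oxaluminole ate complex 4 (not isolated)
Conditions: NaAlH2(OCH2CH2OMe)2 (Red-Al), THF, 0 °C; then I2, THF, −78 °C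
Reagents that add atoms: iodine, II
Why: Alkoxide-directed trans-hydroalumination of the propargylic alcohol puts aluminium on the distal alkyne carbon (C4), and iodinolysis with retention should give the Z-iodoalkene with iodine cis to C6; the carbinol centre is not touched.

Step 3
Reactants: 5 (2Z,4S,5E)-1-[(tert-butyldiphenylsilyl)oxy]-2-iodohepta-2,5-dien-4-ol; 6 2-(bromomethyl)prop-2-enoic acid
Product: 7 (2Z,4S,5E)-1-[(tert-butyldiphenylsilyl)oxy]-2-iodohepta-2,5-dien-4-yl 2-(bromomethyl)prop-2-enoate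
Conditions: DCC, DMAP (5 mol%), CH2Cl2, 0 °C
Reagents that add atoms: none
Why: Steglich esterification of the secondary alcohol with retention at C6; low temperature and only catalytic DMAP limit amine attack on the allylic bromide.

Step 4
Reactants: 7 (2Z,4S,5E)-1-[(tert-butyldiphenylsilyl)oxy]-2-iodohepta-2,5-dien-4-yl 2-(bromomethyl)prop-2-enoate
Product: 8 (5S)-3-(bromomethyl)-5-[(1Z)-3-[(tert-butyldiphenylsilyl)oxy]-2-iodoprop-1-en-1-yl]furan-2(5H)-one
Conditions: second-generation Grubbs catalyst (H2IMes)(PCy3)Cl2Ru=CHPh (10 mol%), toluene, 80 °C, 5 mM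
Reagents that add atoms: none
Why: Ring-closing metathesis between the propenyl group and the 1,1-disubstituted acrylate should close the five-membered butenolide (C7=C11) with loss of propene; the trisubstituted iodoalkene is inert to the ruthenium carbene.

Step 5
Reactants: 9 (R)-citramalic acid
Product: 10 (2R)-2-methylbutane-1,2,4-triol
Conditions: BH3·SMe2, B(OMe)3, THF, 0 °C to rt; MeOH quench
Reagents that add atoms: none
Why: Borane reduction of both carboxylic acids to primary alcohols; the quaternary centre (later C10) is not involved.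

Step 6
Reactants: 10 (2R)-2-methylbutane-1,2,4-triol
Product: 11 2-[(4R)-2,2,4-trimethyl-1,3-dioxolan-4-yl]ethan-1-ol
Conditions: 2,2-dimethoxypropane, p-TsOH (cat.), acetone, rt
Reagents that add atoms: 2,2-dimethoxypropane, COC(C)(C)OC
Why: Acetonide formation under thermodynamic control favours the five-membered dioxolane across the 1,2-diol and leaves the primary hydroxyl of the future C8 free.

Step 7
Reactants: 11 2-[(4R)-2,2,4-trimethyl-1,3-dioxolan-4-yl]ethan-1-ol
Product: 12 2-[(4R)-2,2,4-trimethyl-1,3-dioxolan-4-yl]acetaldehyde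
Conditions: Dess–Martin periodinane, NaHCO3, CH2Cl2, 0 °C to rt
Reagents that add atoms: none
Why: Dess–Martin oxidation of the primary alcohol under buffered conditions that avoid β-elimination of the β-alkoxy aldehyde.

Step 8
Reactants: 8 (5S)-3-(bromomethyl)-5-[(1Z)-3-[(tert-butyldiphenylsilyl)oxy]-2-iodoprop-1-en-1-yl]furan-2(5H)-one; 12 2-[(4R)-2,2,4-trimethyl-1,3-dioxolan-4-yl]acetaldehyde
Product: 13 (4R,5S)-5-[(1Z)-3-[(tert-butyldiphenylsilyl)oxy]-2-iodoprop-1-en-1-yl]-4-{(1S)-1-hydroxy-2-[(4R)-2,2,4-trimethyl-1,3-dioxolan-4-yl]ethyl}-3-methylideneoxolan-2-one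
Conditions: Zn dust, THF/sat. aq NH4Cl (2:1), 0 °C to rt
Reagents that add atoms: none
Why: Barbier-type allylation in which the allylzinc adds through its γ-carbon (C7) in a closed chair-like transition state: attack anti to the C6 side chain sets C7 (trans-lactone), the ring-locked geometry of the allylmetal with the aldehyde residue equatorial should set C8 as S, and the iodoalkene does not insert zinc under these conditions.

Step 9
Reactants: 13 (4R,5S)-5-[(1Z)-3-[(tert-butyldiphenylsilyl)oxy]-2-iodoprop-1-en-1-yl]-4-{(1S)-1-hydroxy-2-[(4R)-2,2,4-trimethyl-1,3-dioxolan-4-yl]ethyl}-3-methylideneoxolan-2-one; 14 (R)-2-methylbutanoic acid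
Product: 15 (1R)-1-[(2S,3R)-2-[(1Z)-3-[(tert-butyldiphenylsilyl)oxy]-2-iodoprop-1-en-1-yl]-4-methylidene-5-oxooxolan-3-yl]-2-[(4R)-2,2,4-trimethyl-1,3-dioxolan-4-yl]ethyl (2R)-2-methylbutanoate
Conditions: PPh3, DIAD, toluene, 0 °C to rt (betaine preformed)
Reagents that add atoms: none
Why: Mitsunobu esterification, in which the carboxylate displaces the C8 alkoxyphosphonium with inversion, so the 8S alcohol should give the 8R ester directly; the acid stereocentre is not involved.

Step 10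
Reactants: 15 (1R)-1-[(2S,3R)-2-[(1Z)-3-[(tert-butyldiphenylsilyl)oxy]-2-iodoprop-1-en-1-yl]-4-methylidene-5-oxooxolan-3-yl]-2-[(4R)-2,2,4-trimethyl-1,3-dioxolan-4-yl]ethyl (2R)-2-methylbutanoate
Product: 16 (1R,3R)-1-[(2S,3R)-2-[(1Z)-3-[(tert-butyldiphenylsilyl)oxy]-2-iodoprop-1-en-1-yl]-4-methylidene-5-oxooxolan-3-yl]-3,4-dihydroxy-3-methylbutyl (2R)-2-methylbutanoate
Conditions: AcOH/H2O/THF (3:1:1), 45 °C
Reagents that add atoms: none
Why: Acid-catalysed hydrolysis of the terminal acetonide; the tert-butyldiphenylsilyl ether, the ester and the lactone should survive aqueous acetic acid.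

Step 11
Reactants: 16 (1R,3R)-1-[(2S,3R)-2-[(1Z)-3-[(tert-butyldiphenylsilyl)oxy]-2-iodoprop-1-en-1-yl]-4-methylidene-5-oxooxolan-3-yl]-3,4-dihydroxy-3-methylbutyl (2R)-2-methylbutanoate
Product: 17 (1R,3R)-1-[(2S,3R)-2-[(1Z)-3-[(tert-butyldiphenylsilyl)oxy]-2-iodoprop-1-en-1-yl]-4-methylidene-5-oxooxolan-3-yl]-3-hydroxy-3-methyl-4-oxobutyl (2R)-2-methylbutanoate
Conditions: SO3·pyridine, DMSO, iPr2NEt, CH2Cl2, 0 °C
Reagents that add atoms: none
Why: Parikh–Doering oxidation of the primary alcohol; the tertiary C10 hydroxyl cannot be oxidised and the α-carbon carries no hydrogen that could epimerise.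

Step 12
Reactants: 17 (1R,3R)-1-[(2S,3R)-2-[(1Z)-3-[(tert-butyldiphenylsilyl)oxy]-2-iodoprop-1-en-1-yl]-4-methylidene-5-oxooxolan-3-yl]-3-hydroxy-3-methyl-4-oxobutyl (2R)-2-methylbutanoate; 18 (triphenylphosphoranylidene)acetaldehyde
Product: 19 (1R,3R,4E)-1-[(2S,3R)-2-[(1Z)-3-[(tert-butyldiphenylsilyl)oxy]-2-iodoprop-1-en-1-yl]-4-methylidene-5-oxooxolan-3-yl]-3-hydroxy-3-methyl-6-oxohex-4-en-1-yl (2R)-2-methylbutanoate
Conditions: toluene, 70 °C
Reagents that add atoms: none
Why: Wittig reaction with a stabilised formyl ylide should give the E-enal (C1=C2) and adds C2 and C3 in one step; the product enal is less electrophilic than the α-oxygenated aldehyde, which limits double homologation.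

Step 13
Reactants: 19 (1R,3R,4E)-1-[(2S,3R)-2-[(1Z)-3-[(tert-butyldiphenylsilyl)oxy]-2-iodoprop-1-en-1-yl]-4-methylidene-5-oxooxolan-3-yl]-3-hydroxy-3-methyl-6-oxohex-4-en-1-yl (2R)-2-methylbutanoate
Product: 20 (1E,4Z,6R,7R,8R,10R)-15-[(tert-butyldiphenylsilyl)oxy]-3,10-dihydroxy-8-[(2R)-2-methylbutanoyloxy]germacra-1,4,11(13)-trien-12,6-olide (both C3 epimers)
Conditions: CrCl2 (20 equiv), NiCl2 (0.2 equiv), degassed DMSO, 2 mM, rt
Reagents that add atoms: none
Why: Zerovalent nickel (formed from NiCl2 by CrCl2) inserts into the C4–I bond, the alkenyl group passes to trivalent chromium, and the nucleophilic alkenylchromium adds 1,2 to the C3 aldehyde, so two electrophilic carbons are joined at the cost of two equivalents of divalent chromium. The closest known reaction type is the intramolecular Nozaki–Hiyama–Kishi coupling of iodoalkene aldehydes used to close nine- and ten-membered carbocycles of terpenoids. The ten-membered carbocycle (C1–C10) closes in the 10-exo-trig mode, the carbonyl oxygen staying outside the new ring. The new C3 carbinol centre is not controlled and need not be, since both epimers are oxidised to the same ketone in step 14. The step needs chemoselectivity for the aldehyde over lactone, ester and conjugate addition (secured by the carbonyl selectivity and low basicity of alkenylchromium reagents), retention of the Z geometry at C4=C5 (secured by the configurationally stable alkenyl–metal bond), and ring closure over oligomerisation (secured by high dilution and by the cis arrangement of C4 and C6 on the Z-alkene next to the trans-fused lactone).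

Step 14
Reactants: 20 (1E,4Z,6R,7R,8R,10R)-15-[(tert-butyldiphenylsilyl)oxy]-3,10-dihydroxy-8-[(2R)-2-methylbutanoyloxy]germacra-1,4,11(13)-trien-12,6-olide
Product: 21 (1E,4Z,6R,7R,8R,10R)-15-[(tert-butyldiphenylsilyl)oxy]-10-hydroxy-8-[(2R)-2-methylbutanoyloxy]-3-oxogermacra-1,4,11(13)-trien-12,6-olide
Conditions: Dess–Martin periodinane, NaHCO3, CH2Cl2, 0 °C
Reagents that add atoms: none
Why: Dess–Martin oxidation of the doubly allylic C3 carbinol (either epimer) to the cross-conjugated dienone; the tertiary alcohol is inert and the E geometry at C1=C2 prevents hemiketal formation with the C10 hydroxyl.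

Step 15
Reactants: 21 (1E,4Z,6R,7R,8R,10R)-15-[(tert-butyldiphenylsilyl)oxy]-10-hydroxy-8-[(2R)-2-methylbutanoyloxy]-3-oxogermacra-1,4,11(13)-trien-12,6-olide
Product: 22 (1E,4Z,6R,7R,8R,10R)-10,15-dihydroxy-8-[(2R)-2-methylbutanoyloxy]-3-oxogermacra-1,4,11(13)-trien-12,6-olide
Conditions: HF·pyridine, pyridine, THF, 0 °C to rt
Reagents that add atoms: none
Why: Fluoride cleavage of the primary silyl ether under buffered conditions that should spare the dienone, the α-methylene lactone, the ester and the tertiary alcohol.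

**Compound list**

1 | tert-butyl(diphenyl)(prop-2-yn-1-yloxy)silane | C#CCO[Si](c1ccccc1)(c1ccccc1)C(C)(C)C | starting material
2 | (E)-but-2-enal | C/C=C/C=O | starting material
3 | (2E,4S)-7-[(tert-butyldiphenylsilyl)oxy]hept-2-en-5-yn-4-ol | O[C@@H](/C=C/C)C#CCO[Si](c1ccccc1)(c1ccccc1)C(C)(C)C | intermediate
4 | sodium oxaluminole ate complex (cyclic alkenylalanate of 3, Al on C4, two 2-methoxyethoxy ligands; not isolated) | COCCO[Al-]1(OCCOC)O[C@@H](/C=C/C)C=C1CO[Si](c2ccccc2)(c2ccccc2)C(C)(C)C.[Na+] | intermediate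
5 | (2Z,4S,5E)-1-[(tert-butyldiphenylsilyl)oxy]-2-iodohepta-2,5-dien-4-ol | O[C@@H](/C=C/C)/C=C(\I)CO[Si](c1ccccc1)(c1ccccc1)C(C)(C)C | intermediate
6 | 2-(bromomethyl)prop-2-enoic acid | C=C(CBr)C(=O)O | starting material
7 | (2Z,4S,5E)-1-[(tert-butyldiphenylsilyl)oxy]-2-iodohepta-2,5-dien-4-yl 2-(bromomethyl)prop-2-enoate | C=C(CBr)C(=O)O[C@@H](/C=C/C)/C=C(\I)CO[Si](c1ccccc1)(c1ccccc1)C(C)(C)C | intermediate
8 | (5S)-3-(bromomethyl)-5-[(1Z)-3-[(tert-butyldiphenylsilyl)oxy]-2-iodoprop-1-en-1-yl]furan-2(5H)-one | BrCC1=C[C@@H](/C=C(\I)CO[Si](c2ccccc2)(c2ccccc2)C(C)(C)C)OC1=O | intermediate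
9 | (R)-citramalic acid | C[C@@](O)(CC(=O)O)C(=O)O | starting material
10 | (2R)-2-methylbutane-1,2,4-triol | OCC[C@@](C)(O)CO | intermediate
11 | 2-[(4R)-2,2,4-trimethyl-1,3-dioxolan-4-yl]ethan-1-ol | OCC[C@]1(C)COC(C)(C)O1 | intermediate
12 | 2-[(4R)-2,2,4-trimethyl-1,3-dioxolan-4-yl]acetaldehyde | O=CC[C@]1(C)COC(C)(C)O1 | intermediate
13 | (4R,5S)-5-[(1Z)-3-[(tert-butyldiphenylsilyl)oxy]-2-iodoprop-1-en-1-yl]-4-{(1S)-1-hydroxy-2-[(4R)-2,2,4-trimethyl-1,3-dioxolan-4-yl]ethyl}-3-methylideneoxolan-2-one | C=C1C(=O)O[C@H](/C=C(\I)CO[Si](c2ccccc2)(c2ccccc2)C(C)(C)C)[C@H]1[C@@H](O)C[C@]3(C)COC(C)(C)O3 | intermediate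
14 | (R)-2-methylbutanoic acid | CC[C@@H](C)C(=O)O | starting material
15 | (1R)-1-[(2S,3R)-2-[(1Z)-3-[(tert-butyldiphenylsilyl)oxy]-2-iodoprop-1-en-1-yl]-4-methylidene-5-oxooxolan-3-yl]-2-[(4R)-2,2,4-trimethyl-1,3-dioxolan-4-yl]ethyl (2R)-2-methylbutanoate | C=C1C(=O)O[C@H](/C=C(\I)CO[Si](c2ccccc2)(c2ccccc2)C(C)(C)C)[C@H]1[C@H](OC(=O)[C@H](C)CC)C[C@]3(C)COC(C)(C)O3 | intermediate
16 | (1R,3R)-1-[(2S,3R)-2-[(1Z)-3-[(tert-butyldiphenylsilyl)oxy]-2-iodoprop-1-en-1-yl]-4-methylidene-5-oxooxolan-3-yl]-3,4-dihydroxy-3-methylbutyl (2R)-2-methylbutanoate | C=C1C(=O)O[C@H](/C=C(\I)CO[Si](c2ccccc2)(c2ccccc2)C(C)(C)C)[C@H]1[C@H](OC(=O)[C@H](C)CC)C[C@@](C)(O)CO | intermediate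
17 | (1R,3R)-1-[(2S,3R)-2-[(1Z)-3-[(tert-butyldiphenylsilyl)oxy]-2-iodoprop-1-en-1-yl]-4-methylidene-5-oxooxolan-3-yl]-3-hydroxy-3-methyl-4-oxobutyl (2R)-2-methylbutanoate | C=C1C(=O)O[C@H](/C=C(\I)CO[Si](c2ccccc2)(c2ccccc2)C(C)(C)C)[C@H]1[C@H](OC(=O)[C@H](C)CC)C[C@@](C)(O)C=O | intermediate
18 | (triphenylphosphoranylidene)acetaldehyde | O=CC=P(c1ccccc1)(c1ccccc1)c1ccccc1 | starting material
19 | (1R,3R,4E)-1-[(2S,3R)-2-[(1Z)-3-[(tert-butyldiphenylsilyl)oxy]-2-iodoprop-1-en-1-yl]-4-methylidene-5-oxooxolan-3-yl]-3-hydroxy-3-methyl-6-oxohex-4-en-1-yl (2R)-2-methylbutanoate | C=C1C(=O)O[C@H](/C=C(\I)CO[Si](c2ccccc2)(c2ccccc2)C(C)(C)C)[C@H]1[C@H](OC(=O)[C@H](C)CC)C[C@@](C)(O)/C=C/C=O | intermediate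
20 | (1E,4Z,6R,7R,8R,10R)-15-[(tert-butyldiphenylsilyl)oxy]-3,10-dihydroxy-8-[(2R)-2-methylbutanoyloxy]germacra-1,4,11(13)-trien-12,6-olide (C3 epimers) | C=C1C(=O)O[C@@H]2/C=C(/CO[Si](c3ccccc3)(c3ccccc3)C(C)(C)C)C(O)/C=C/[C@](C)(O)C[C@@H](OC(=O)[C@H](C)CC)[C@@H]12 | intermediate
21 | (1E,4Z,6R,7R,8R,10R)-15-[(tert-butyldiphenylsilyl)oxy]-10-hydroxy-8-[(2R)-2-methylbutanoyloxy]-3-oxogermacra-1,4,11(13)-trien-12,6-olide | C=C1C(=O)O[C@@H]2/C=C(/CO[Si](c3ccccc3)(c3ccccc3)C(C)(C)C)C(=O)/C=C/[C@](C)(O)C[C@@H](OC(=O)[C@H](C)CC)[C@@H]12 | intermediate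
22 | (1E,4Z,6R,7R,8R,10R)-10,15-dihydroxy-8-[(2R)-2-methylbutanoyloxy]-3-oxogermacra-1,4,11(13)-trien-12,6-olide | C=C1C(=O)O[C@@H]2/C=C(/CO)C(=O)/C=C/[C@](C)(O)C[C@@H](OC(=O)[C@H](C)CC)[C@@H]12 | target

**Step count**
Total: 15 steps. Longest linear sequence: 12 steps (steps 1–4 and 8–15, from 1 and 2 to 22).

**Steps most likely to fail, with fallbacks**

Step 13. Ring closure may lose out to protodeiodination of the alkenyl metal or to oligomerisation, because the ten-membered ring with an E and a Z alkene is strained. The fallback makes the C3–C4 bond between two molecules and closes the ring at C1=C2 instead. It sets out from 15. Coupling of 15 with diethyl (2-oxoethyl)phosphonate under CrCl2/NiCl2 in DMSO should give the β-hydroxyphosphonate F3. Dess–Martin oxidation gives the β-ketophosphonate F4. Aqueous acetic acid removes the acetonide to give the diol F5. Parikh–Doering oxidation gives the aldehyde F6. An intramolecular Horner–Wadsworth–Emmons reaction (LiCl, iPr2NEt, MeCN, high dilution) should then form the E-enone and come back to the route at 21.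

Step 9. The hindered C8 alkoxyphosphonium may eliminate or fail to be displaced by the weakly acidic, α-branched carboxylic acid. The fallback inverts C8 by oxidation and reduction instead of substitution. It sets out from 13. Dess–Martin oxidation gives the C8 ketone F1. Reduction with (S)-2-methyl-CBS-oxazaborolidine and catecholborane is expected to give the 8R alcohol F2 under reagent control. Steglich acylation of F2 with 14 (DCC, DMAP) proceeds with retention and comes back to the route at 15. Should step 8 deliver the 8R alcohol F2 directly, the same acylation applies.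

Step 1. Enantioselectivity may be insufficient with a non-activated alkyne donor and a simple enal. The fallback sets the C6 centre by asymmetric reduction instead of asymmetric addition. It sets out from 1 and 2. Deprotonation of 1 with n-BuLi (THF, −78 °C) and addition to 2 gives the racemic alcohol F7. MnO2 in CH2Cl2 oxidises it to the enynone F8. Midland reduction with (S)-Alpine-Borane, in which the alkynyl group acts as the small substituent, should give the S alcohol and come back to the route at 3.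

**Further compounds**

F1 | step 9 | C8 ketone of 13: (4S,5S)-5-[(1Z)-3-[(tert-butyldiphenylsilyl)oxy]-2-iodoprop-1-en-1-yl]-3-methylidene-4-{[(4R)-2,2,4-trimethyl-1,3-dioxolan-4-yl]acetyl}oxolan-2-one | C=C1C(=O)O[C@H](/C=C(\I)CO[Si](c2ccccc2)(c2ccccc2)C(C)(C)C)[C@H]1C(=O)C[C@]3(C)COC(C)(C)O3
F2 | step 9 | C8 epimer of 13: (4R,5S)-5-[(1Z)-3-[(tert-butyldiphenylsilyl)oxy]-2-iodoprop-1-en-1-yl]-4-{(1R)-1-hydroxy-2-[(4R)-2,2,4-trimethyl-1,3-dioxolan-4-yl]ethyl}-3-methylideneoxolan-2-one | C=C1C(=O)O[C@H](/C=C(\I)CO[Si](c2ccccc2)(c2ccccc2)C(C)(C)C)[C@H]1[C@H](O)C[C@]3(C)COC(C)(C)O3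
F3 | step 13 | β-hydroxyphosphonate: analogue of 15 in which iodine on C4 is replaced by CH(OH)CH2P(O)(OEt)2 (C3 epimers) | C=C1C(=O)O[C@H](/C=C(/CO[Si](c2ccccc2)(c2ccccc2)C(C)(C)C)C(O)CP(=O)(OCC)OCC)[C@H]1[C@H](OC(=O)[C@H](C)CC)C[C@]3(C)COC(C)(C)O3
F4 | step 13 | β-ketophosphonate: C3 ketone of F3 | C=C1C(=O)O[C@H](/C=C(/CO[Si](c2ccccc2)(c2ccccc2)C(C)(C)C)C(=O)CP(=O)(OCC)OCC)[C@H]1[C@H](OC(=O)[C@H](C)CC)C[C@]3(C)COC(C)(C)O3
F5 | step 13 | diol: F4 without the acetonide (free C10 and C1 hydroxyls) | C=C1C(=O)O[C@H](/C=C(/CO[Si](c2ccccc2)(c2ccccc2)C(C)(C)C)C(=O)CP(=O)(OCC)OCC)[C@H]1[C@H](OC(=O)[C@H](C)CC)C[C@@](C)(O)CO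
F6 | step 13 | keto-phosphonate aldehyde: F5 with C1 oxidised to the aldehyde | C=C1C(=O)O[C@H](/C=C(/CO[Si](c2ccccc2)(c2ccccc2)C(C)(C)C)C(=O)CP(=O)(OCC)OCC)[C@H]1[C@H](OC(=O)[C@H](C)CC)C[C@@](C)(O)C=O
F7 | step 1 | racemic (2E)-7-[(tert-butyldiphenylsilyl)oxy]hept-2-en-5-yn-4-ol | C/C=C/C(O)C#CCO[Si](c1ccccc1)(c1ccccc1)C(C)(C)C
F8 | step 1 | (2E)-7-[(tert-butyldiphenylsilyl)oxy]hept-2-en-5-yn-4-one | C/C=C/C(=O)C#CCO[Si](c1ccccc1)(c1ccccc1)C(C)(C)C
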